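(The runs come from a simulation on assumed constants, noise included.)

A flat product curve is easily taken for a finished reaction, so before you trust this plateau, count what it cost in reagent. Wednesday's run is the very flask asked about, followed so far.

| flask | substrate | reagent | remark | time |
|---|---|---|---|---|
| Wednesday's | 5 mM | 6.5 mM | the very flask that is asked about, followed so far |  |
| flask | 5.0 mM | 6.50 mM |  | 10 min |

Wednesday's run (percent of the substrate charged)

| time / min | product / % |
|---|---|
| 0.500 | 21.9 |
| 1.50 | 36.1 |
| 3.00 | 37.0 |
| 4.00 | 36.8 |
| 6.00 | 37.9 |

(each reading ± 0.5 percentage points)

- summer: at 10 min add substrate, 50.0% of the amount charged, then wait 10 min
- dawn: at 10 min add reagent, 50.0% of the amount charged, then wait 10 min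
- winter: change nothing and wait 10 min more
- dusk: at 10 min take out 90% of the product then present, then wait 10 min

* product, in percent of the substrate first charged, at 10 min
* which option adds most product ("none" when 2 percentage points or less is all one gets) (summer / dawn / winter / dusk / none)
* product present, with what was taken out counted in, in percent of the substrate first charged, after summer
* product present, with what was taken out counted in, in percent of the substrate first charged, after dawn

- product taken out counts as made
- steps that have been proposed: substrate + reagent -> intermediate A; intermediate A -> intermediate B; substrate <-> intermediate C; reagent + intermediate A <-> intermediate D; reagent + intermediate B -> product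
- additions bring no volume worth counting

The proposed path: substrate and reagent give intermediate A, intermediate A gives intermediate B, and intermediate B takes a second reagent to give product. On the side, substrate exchanges with intermediate C, and intermediate A can bind reagent as intermediate D.

Take the run in slow motion. In the first instants both reagent steps are quick: at 0.500 min Wednesday's flask already reads 21.9%, and that product alone has cost 2.19 mM of reagent, a third of the charge, before counting what entered and stopped halfway. By 1.50 min it reads 36.1%. Then the curve lies down: replace the readings from 3.00 min to 6.00 min by their mean, 37.2%, or 1.86 mM. That mean carries a scatter of 0.29 percentage points, and the last reading stands 0.67 points above it, so a slow drift may hide there.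

Now suppose reagent is the limiting reagent, with none of its 6.50 mM free on the plateau. Reagent charged less twice the product gives 2.78 mM, the stranded reagent: reagent that went in without reaching product. As an estimate, take each unit of it as material that wants one more reagent, although on the proposed steps intermediate D already holds two reagent and wants none. My own reckoning follows. Now stays near 37.2%. Winter, summer and dusk bring no reagent, so I expect each to stay within the 2 points margin. Dawn brings 3.25 mM, more than the stranded amount, so on that estimate product reaches 92.8%.

The forecast gives 37.5% now, 37.8% after summer, 93.5% after dawn and dawn as best, holding that “the reagent has run out”; its dawn figure stands above mine.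

    substrate + reagent → intermediate A (k = 31.0 /M/s)
    intermediate A → intermediate B (k = 0.0280 /s)
    substrate ⇌ intermediate C (K = 0.530, k = 0.0120 /s)
    reagent + intermediate A ⇌ intermediate D (K = 2300 /M, k = 1.30 /M/s)
    reagent + intermediate B → product (k = 44.0 /M/s)

The flask gives 37.9% now, 38.5% after summer and 93.4% after dawn, and dawn gains 56 points. Free reagent at 10.0 min is 0.013% of its charge. Stranded reagent reckoned from that product is 54.2% of the substrate charged, and the flask's intermediate A and intermediate B plus twice its intermediate D give 54.2%. The neighbour flask charged with 8.5 mM of substrate, 0.765 equiv of reagent, ends with 0% free reagent and 8.69% product. Its stranded reagent comes to 59.1% of its substrate, and its intermediate A and intermediate B plus twice its intermediate D stand at 59.1%.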